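## Retrosynthetic overview

1. Kanzonol T comes from its fully silylated form in one fluoride step. Ring A (C4a–C5–C6–C7–C8–C8a) is the last ring made and is disconnected at C8–C8a and C6–C7.
2. The strategy rests on the fusion bond C4a=C8a between rings A and C. This bond can already exist as a C=C of a monocyclic 4-pyranone that holds O1, C2, the C3 aryl group and C4=O. Together with the enol ether C5=C6 of an acyl group on C4a it forms the diene C8a=C4a–C5=C6, electrophilic at C8a (β to C4=O) and nucleophilic at C6. HC≡C–OSi(i-Pr)3 has the opposite polarity and supplies C8–H and C7–O, so the 5,7-dioxygen/6-alkyl/8-H pattern follows from connectivity.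
3. Ring C comes from the 1,3-diketone ArCH2CO–CH2–COR, two C1 units (C2 and C8a) from DMF dimethyl acetal, and O1 from water. The diketone comes from aldol addition and oxidation of the chromenylacetaldehyde with the kinetic enolate of silylated 6-hydroxy-6-methylheptan-2-one.
4. The chromene aldehyde comes from 2,4-dihydroxybenzaldehyde and 3-methylbut-2-enal. The ynol ether comes from ethynyltrimethylsilane by acetylide oxidation, O-silylation and C-desilylation.
5. Order of ring formation: the dimethylpyran ring on ring B first, then ring C (the 4-pyranone), then ring A.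

Key step: step 13

Remark: isoflavone numbering (O1, C2, C3, C4, C4a, C5–C8, C8a, ring B primed) is used for all precursors; Ar = 5-(tert-butyldimethylsilyloxy)-2,2-dimethyl-2H-chromen-6-yl; TBS, TES and TIPS are tert-butyldimethylsilyl, triethylsilyl and triisopropylsilyl; the target is achiral, so 11 and 23 are handled as racemates whose stereocentres are removed again.

## Route

Step 1
Reactants: 1 2,4-dihydroxybenzaldehyde; 2 3-methylbut-2-enal
Product: 3 5-hydroxy-2,2-dimethyl-2H-chromene-6-carbaldehyde
Conditions: Ca(OH)2, MeOH, rt
Reagents that add atoms: none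
Why: Formal [3+3] chromene annulation (aldol-type C-alkylation at C3 of the resorcinol, dehydration to an ortho-quinone methide, oxa-6π electrocyclisation), in which the 2-OH is held in a hydrogen bond to the aldehyde, so the 4-OH closes the ring and the angular 5-hydroxy-6-formyl isomer should form.

Step 2
Reactants: 3 5-hydroxy-2,2-dimethyl-2H-chromene-6-carbaldehyde
Product: 4 5-(tert-butyldimethylsilyloxy)-2,2-dimethyl-2H-chromene-6-carbaldehyde
Conditions: TBSCl, imidazole, DMAP (cat.), DMF, rt → 40 °C
Reagents that add atoms: tert-butyldimethylsilyl chloride, CC(C)(C)[Si](C)(C)Cl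
Why: Imidazole-promoted O-silylation of a phenol next to a non-enolisable aldehyde, giving a silyl ether that is shielded by two ortho substituents.

Step 3
Reactants: 4 5-(tert-butyldimethylsilyloxy)-2,2-dimethyl-2H-chromene-6-carbaldehyde
Product: 5 6-(2-methoxyethenyl)-5-(tert-butyldimethylsilyloxy)-2,2-dimethyl-2H-chromene (E/Z mixture)
Conditions: Ph3P(CH2OMe)Cl, NaN(SiMe3)2, THF, 0 °C; then 4, −78 °C → rt
Reagents that add atoms: (methoxymethyl)triphenylphosphonium chloride, COC[P+](c1ccccc1)(c1ccccc1)c1ccccc1.[Cl-]
Why: Wittig methoxymethylenation for one-carbon homologation of an aromatic aldehyde; the olefin geometry does not matter because both isomers hydrolyse to the same aldehyde.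

Step 4
Reactants: 5 6-(2-methoxyethenyl)-5-(tert-butyldimethylsilyloxy)-2,2-dimethyl-2H-chromene
Product: 6 2-[5-(tert-butyldimethylsilyloxy)-2,2-dimethyl-2H-chromen-6-yl]acetaldehyde (ArCH2CHO)
Conditions: 2 M aq HCl, THF, 40 °C; used without storage
Reagents that add atoms: water, O
Why: Acid-catalysed enol ether hydrolysis, which a hindered aryl silyl ether and a 2,2-dimethylchromene both tolerate (any hydration of the chromene reverts to the conjugated olefin).

Step 5
Reactants: 7 6-methylhept-5-en-2-one
Product: 8 6-hydroxy-6-methylheptan-2-one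
Conditions: 35% aq H2SO4, 0 °C → rt
Reagents that add atoms: water, O
Why: Markovnikov acid-catalysed hydration of a trisubstituted olefin through the tertiary cation, with the ketone unaffected.

Step 6
Reactants: 8 6-hydroxy-6-methylheptan-2-one
Product: 9 6-methyl-6-(triethylsilyloxy)heptan-2-one
Conditions: TESCl, imidazole, DMAP (cat.), DMF, rt
Reagents that add atoms: triethylsilyl chloride, CC[Si](Cl)(CC)CC
Why: O-silylation of a tertiary alcohol with a small silyl chloride under conditions too mild to enolise the ketone.

Step 7
Reactants: 9 6-methyl-6-(triethylsilyloxy)heptan-2-one; 6 ArCH2CHO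
Product: 11 racemic 1-Ar-2-hydroxy-8-methyl-8-(triethylsilyloxy)nonan-4-one, via lithium enolate 10 (not isolated)
Conditions: LiN(i-Pr)2, THF, −78 °C; then 6, −78 °C; AcOH quench at −78 °C
Reagents that add atoms: none
Why: Directed crossed aldol addition of the kinetic (methyl-side) lithium enolate to the aldehyde, quenched cold to suppress proton transfer and silyl migration; the carbinol centre forms without control (racemic) and is removed in step 8.

Step 8
Reactants: 11 racemic aldol
Product: 12 1-Ar-8-methyl-8-(triethylsilyloxy)nonane-2,4-dione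
Conditions: IBX, EtOAc, 75 °C
Reagents that add atoms: none
Why: IBX oxidation of a β-hydroxy ketone to the 1,3-diketone, a neutral method that avoids over-oxidation at the central carbon and spares silyl ethers and the chromene.

Step 9
Reactants: 12 1,3-diketone; 13 N,N-dimethylformamide dimethyl acetal
Product: 16 3-[5-methyl-5-(triethylsilyloxy)hexanoyl]-5-Ar-4H-pyran-4-one, via mono-enaminone 14 (not isolated), via bis-enaminone 15 (not isolated)
Conditions: 13 (4 equiv), PhMe, rt → 100 °C; evaporate; AcOH, THF–H2O, rt → 40 °C
Reagents that add atoms: water, O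
Why: Double aminomethylenation (enaminone formation) at the two most acidic methylenes, the central one (C4a) first and the benzylic one (C3) on heating, followed by hydrolytic closure with loss of two dimethylamine molecules; this is the bis-enaminone synthesis of 4-pyranones, and the unactivated C6 methylene should condense far more slowly.

Step 10
Reactants: 16 3-acyl-5-aryl-4-pyranone
Product: 17 3-[(1Z)-1-(tert-butyldimethylsilyloxy)-5-methyl-5-(triethylsilyloxy)hex-1-en-1-yl]-5-Ar-4H-pyran-4-one
Conditions: TBSOTf, Et3N, CH2Cl2, −78 → 0 °C; filtration through Et3N-deactivated silica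
Reagents that add atoms: tert-butyldimethylsilyl triflate, CC(C)(C)[Si](C)(C)OS(=O)(=O)C(F)(F)F
Why: Soft enolisation (silyl triflate with a tertiary amine) at C6–H2, the only enolisable position; allylic strain between the chain and the pyranone favours the (Z)-enol ether, which carries the chain on the outside of the s-cis diene.

Step 11
Reactants: 18 ethynyltrimethylsilane
Product: 21 1-(triisopropylsilyloxy)-2-(trimethylsilyl)acetylene, via lithium trimethylsilylacetylide 19 (not isolated), via lithium trimethylsilylethynolate 20 (not isolated)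
Conditions: n-BuLi, THF, −78 °C; LiOOt-Bu (from t-BuOOH and LiN(SiMe3)2, THF, −78 °C), −78 → −10 °C; TIPSOTf, −78 → 0 °C
Reagents that add atoms: tert-butyl hydroperoxide, CC(C)(C)OO; triisopropylsilyl triflate, CC(C)[Si](C(C)C)(C(C)C)OS(=O)(=O)C(F)(F)F
Why: Oxidation of a lithium acetylide with lithium tert-butyl peroxide gives the ynolate, which a bulky silyl triflate traps on oxygen; the trimethylsilyl group blocks the carbon terminus so that silylketene formation is closed off.

Step 12
Reactants: 21 1-(triisopropylsilyloxy)-2-(trimethylsilyl)acetylene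
Product: 22 (triisopropylsilyloxy)acetylene
Conditions: K2CO3 (0.1 equiv), MeOH–THF, 0 °C, short contact; pentane extraction, used at once
Reagents that add atoms: none
Why: Methoxide-catalysed protodesilylation of an alkynylsilane, in which attack at the unhindered SiMe3 should be much faster than at the shielded Si(i-Pr)3 on oxygen.

Step 13
Reactants: 17 (Z)-silyl enol ether diene; 22 (triisopropylsilyloxy)acetylene
Product: 24 tetrakis-silyl Kanzonol T (5-O-TBS/7-O-TIPS/2'-O-TBS/side-chain O-TES), via cis-6,8a-dihydro cycloadduct 23 (not isolated)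
Conditions: 22 (2 equiv), AgNTf2 (10 mol %), 4 Å MS, CH2Cl2, −20 °C → rt; solvent and excess 22 evaporated in the same flask; DDQ (1.2 equiv), PhMe, 0 °C
Reagents that add atoms: none
Why: Proposed new method: the reaction is expected to be a polar, strongly asynchronous or stepwise [4+2] cycloaddition in which the nucleophilic CH terminus of 22 (future C8) adds to C8a, the β-carbon of the C8a=C4a–C4=O enone, and the resulting silyl ketenium carbon (C7) is captured by C6, the γ-terminus of the siloxy-dienolate, closing ring A as a six-membered carbocycle in the [4+2] mode to give the 6,8a-dihydroarene 23. The closest known reactions are the AgNTf2-catalysed [2+2] additions of siloxyalkynes to enones and unsaturated esters, their silver-catalysed formal inverse-demand Diels–Alder reactions with 1,2-diazines, and the inverse-demand Diels–Alder/aromatisation of 3-vinylchromones with enamines that leads to xanthones; a monocyclic 4-pyranone with a 1-siloxyalkenyl group has not been used as the diene, and the silver salt is included because C8a of a vinylogous ester is too weak an electrophile to rely on a purely thermal reaction. Regiochemistry needs no outside control, since the only pairing of matched polarity joins C8 to C8a and C7 to C6, placing oxygen on C7 and hydrogen on C8. Periselectivity and site selectivity rest on the substrate: collapse of the zwitterion at C4a ([2+2]) would build a strained cyclobutene with a quaternary carbon and should be reversible, attack at C2 finds no second double bond to close on, and closure at C6 is irreversible and keeps the conjugated C5(OSi)=C4a–C4=O unit. The (Z)-enol ether holds the side chain outside the s-cis diene, so a suprafacial addition sets C6–H and C8a–H cis in racemic 23, but both centres are erased on aromatisation and 24 has no stereocentre. DDQ takes the C8a hydride (α to O1 and vinylogously stabilised by the C7 silyloxy group) and C6–H is then lost as a proton; this must outrun the 1,4-elimination of O1 from C8a with C6–H, so the medium is kept free of base and protic acid and the oxidant is added cold as soon as 17 is consumed.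

Step 14
Reactants: 24 tetrakis-silyl Kanzonol T
Product: 25 Kanzonol T
Conditions: TBAF (6 equiv), AcOH (6 equiv), THF, 0 °C → rt
Reagents that add atoms: none
Why: Global fluoride desilylation, in which the three aryl silyl ethers cleave quickly and the tertiary TES ether follows at rt; the acetic acid buffer prevents base-induced opening of ring C or addition of the 2'-phenoxide to C2, and the absence of strong acid prevents the side-chain alcohol from closing onto O5 or O7 as a chroman.

## Compound list

1 | 2,4-dihydroxybenzaldehyde | O=Cc1ccc(O)cc1O | starting material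
2 | 3-methylbut-2-enal | CC(C)=CC=O | starting material
3 | 5-hydroxy-2,2-dimethyl-2H-chromene-6-carbaldehyde | O=Cc1ccc2OC(C)(C)C=Cc2c1O | intermediate
4 | 5-(tert-butyldimethylsilyloxy)-2,2-dimethyl-2H-chromene-6-carbaldehyde | O=Cc1ccc2OC(C)(C)C=Cc2c1O[Si](C)(C)C(C)(C)C | intermediate
5 | 6-(2-methoxyethenyl)-5-(tert-butyldimethylsilyloxy)-2,2-dimethyl-2H-chromene (E/Z mixture) | COC=Cc1ccc2OC(C)(C)C=Cc2c1O[Si](C)(C)C(C)(C)C | intermediate
6 | 2-[5-(tert-butyldimethylsilyloxy)-2,2-dimethyl-2H-chromen-6-yl]acetaldehyde | O=CCc1ccc2OC(C)(C)C=Cc2c1O[Si](C)(C)C(C)(C)C | intermediate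
7 | 6-methylhept-5-en-2-one | CC(C)=CCCC(C)=O | starting material
8 | 6-hydroxy-6-methylheptan-2-one | CC(=O)CCCC(C)(C)O | intermediate
9 | 6-methyl-6-(triethylsilyloxy)heptan-2-one | CC(=O)CCCC(C)(C)O[Si](CC)(CC)CC | intermediate
10 | lithium 6-methyl-6-(triethylsilyloxy)hept-1-en-2-olate | [Li+].[O-]C(=C)CCCC(C)(C)O[Si](CC)(CC)CC | intermediate
11 | 1-Ar-2-hydroxy-8-methyl-8-(triethylsilyloxy)nonan-4-one (racemic) | CC(C)(O[Si](CC)(CC)CC)CCCC(=O)CC(O)Cc1ccc2OC(C)(C)C=Cc2c1O[Si](C)(C)C(C)(C)C | intermediate
12 | 1-Ar-8-methyl-8-(triethylsilyloxy)nonane-2,4-dione | CC(C)(O[Si](CC)(CC)CC)CCCC(=O)CC(=O)Cc1ccc2OC(C)(C)C=Cc2c1O[Si](C)(C)C(C)(C)C | intermediate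
13 | N,N-dimethylformamide dimethyl acetal | COC(OC)N(C)C | starting material
14 | mono-enaminone: 12 with =CH–NMe2 on the central carbon C3 of the nonanedione | CN(C)C=C(C(=O)CCCC(C)(C)O[Si](CC)(CC)CC)C(=O)Cc1ccc2OC(C)(C)C=Cc2c1O[Si](C)(C)C(C)(C)C | intermediate
15 | bis-enaminone: 12 with =CH–NMe2 on the central carbon and on the benzylic carbon | CN(C)C=C(C(=O)CCCC(C)(C)O[Si](CC)(CC)CC)C(=O)C(=CN(C)C)c1ccc2OC(C)(C)C=Cc2c1O[Si](C)(C)C(C)(C)C | intermediate
16 | 3-[5-methyl-5-(triethylsilyloxy)hexanoyl]-5-Ar-4H-pyran-4-one | CC(C)(O[Si](CC)(CC)CC)CCCC(=O)c1cocc(-c2ccc3OC(C)(C)C=Cc3c2O[Si](C)(C)C(C)(C)C)c1=O | intermediate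
17 | 3-[(1Z)-1-(tert-butyldimethylsilyloxy)-5-methyl-5-(triethylsilyloxy)hex-1-en-1-yl]-5-Ar-4H-pyran-4-one | O=c1c(-c2ccc3c(c2O[Si](C)(C)C(C)(C)C)C=CC(C)(C)O3)cocc1/C(O[Si](C)(C)C(C)(C)C)=C/CCC(C)(C)O[Si](CC)(CC)CC | intermediate
18 | ethynyltrimethylsilane | C#C[Si](C)(C)C | starting material
19 | lithium (trimethylsilyl)acetylide | [Li]C#C[Si](C)(C)C | intermediate
20 | lithium 2-(trimethylsilyl)ethynolate | [Li+].[O-]C#C[Si](C)(C)C | intermediate
21 | 1-(triisopropylsilyloxy)-2-(trimethylsilyl)acetylene | C[Si](C)(C)C#CO[Si](C(C)C)(C(C)C)C(C)C | intermediate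
22 | (triisopropylsilyloxy)acetylene | C#CO[Si](C(C)C)(C(C)C)C(C)C | intermediate
23 | 6,8a-dihydro cycloadduct, C6–H and C8a–H cis (racemic, relative configuration drawn) | CC(C)(O[Si](CC)(CC)CC)CC[C@H]1C(O[Si](C(C)C)(C(C)C)C(C)C)=C[C@H]2OC=C(c3ccc4OC(C)(C)C=Cc4c3O[Si](C)(C)C(C)(C)C)C(=O)C2=C1O[Si](C)(C)C(C)(C)C | intermediate
24 | tetrakis-silyl Kanzonol T (5-O-TBS, 7-O-TIPS, 2'-O-TBS, side-chain O-TES) | CC(C)(O[Si](CC)(CC)CC)CCc1c(O[Si](C(C)C)(C(C)C)C(C)C)cc2occ(-c3ccc4c(c3O[Si](C)(C)C(C)(C)C)C=CC(C)(C)O4)c(=O)c2c1O[Si](C)(C)C(C)(C)C | intermediate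
25 | Kanzonol T | CC(C)(O)CCc1c(O)cc2occ(-c3ccc4c(c3O)C=CC(C)(C)O4)c(=O)c2c1O | target

## Step count and risks

Total step count: 14.
Longest linear sequence: 10 steps (steps 1–4, 7–10, 13, 14, from 2,4-dihydroxybenzaldehyde).

**Steps most likely to fail**

1. **Step 13.**
   - What may go wrong: C8a may be too weakly electrophilic, so that oligomerisation of the ynol ether or self-addition of the enol ether overtakes the cycloaddition. The zwitterion may collapse in the [2+2] mode. The cycloadduct may also lose O1 from C8a by 1,4-elimination with C6–H before the oxidant acts, which would aromatise ring A at the cost of ring C.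
   - Fallback: it uses known reactions only, sets out from 16 and comes back at 25. The same two bonds are made one at a time, with the oxidation placed between them, so that C8a is sp2 again before any base is used.
   - First, 16 is treated with commercial 1-(tert-butyldimethylsilyloxy)-1-methoxyethene and catalytic TBSOTf in CH2Cl2 at −78 °C. This is a Mukaiyama–Michael addition to the silyloxypyrylium form of a 4-pyranone; C8a is the doubly activated site, β to both C4=O and C5=O. It should give the racemic 4-silyloxy-2H-pyran-2-ylacetate F1.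
   - DDQ then removes the C8a hydride and the silyl group is lost on work-up, giving the methyl (3-acyl-5-aryl-4-oxo-4H-pyran-2-yl)acetate F2.
   - LiN(SiMe3)2 (3 equiv, THF, −78 → 0 °C) should then bring about the Dieckmann-type condensation of C6 on the ester carbon C7. This is the cyclisation that turns 2-acylphenylacetic esters into naphthalene-1,3-diols. Tautomerisation gives the 5,7-dihydroxyisoflavone bis-silyl ether F3.
   - The conditions of step 14 convert F3 into 25.

2. **Step 9.**
   - What may go wrong: the second condensation at the hindered benzylic methylene may stall or compete with condensation at C6. The aryl silyl ether may be cleaved by hot methanol and dimethylamine, after which the free phenol would close onto the enaminone carbon. The TES ether may also be lost in the acidic closure; this last loss would be repaired by the silyl triflate of step 10.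
   - Fallback: it sets out from 12 and comes back at 16.
   - One equivalent of 13 at rt stops at 14, which is isolated.
   - The benzylic position is deprotonated with LiN(SiMe3)2 (2.2 equiv, THF, −78 °C) and C-formylated with ethyl formate (crossed Claisen condensation of an enaminone anion) to give the hydroxymethylene enaminone F4.
   - On acetic acid quench F4 closes by addition–elimination of its enol oxygen at the aminomethylene carbon, giving 16. Here O1 comes from the formate, and the substrate is never heated with amine or methanol.

3. **Step 12.**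
   - What may go wrong: an ynolate is a good leaving group, so cleavage of the O–Si bond followed by methanolysis may compete with C–Si cleavage. The volatile, sensitive product may also be lost on isolation.
   - Fallback: it sets out from 21 (together with 17) and comes back at 25.
   - 21 is used itself as the dienophile under the conditions of step 13. Oxygen and silicon both direct the electrophilic carbon C8a to the silylated alkyne carbon, so the orientation is unchanged.
   - This should give, through the 8-trimethylsilyl cycloadduct F5, the 8-trimethylsilyl tetrakis-silyl isoflavone F6.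
   - The conditions of step 14 then also remove the C8 silyl group, by ipso-protonation of the electron-rich ring A phenoxide and fluoride attack on silicon.

## Further compounds

F1 | step 13 | methyl 2-{3-[5-methyl-5-(triethylsilyloxy)hexanoyl]-4-(tert-butyldimethylsilyloxy)-5-Ar-2H-pyran-2-yl}acetate (racemic) | COC(=O)CC1OC=C(c2ccc3OC(C)(C)C=Cc3c2O[Si](C)(C)C(C)(C)C)C(O[Si](C)(C)C(C)(C)C)=C1C(=O)CCCC(C)(C)O[Si](CC)(CC)CC
F2 | step 13 | methyl 2-{3-[5-methyl-5-(triethylsilyloxy)hexanoyl]-4-oxo-5-Ar-4H-pyran-2-yl}acetate | COC(=O)Cc1occ(-c2ccc3OC(C)(C)C=Cc3c2O[Si](C)(C)C(C)(C)C)c(=O)c1C(=O)CCCC(C)(C)O[Si](CC)(CC)CC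
F3 | step 13 | Kanzonol T 2'-O-TBS, side-chain O-TES bis-silyl ether | CC(C)(O[Si](CC)(CC)CC)CCc1c(O)cc2occ(-c3ccc4OC(C)(C)C=Cc4c3O[Si](C)(C)C(C)(C)C)c(=O)c2c1O
F4 | step 9 | hydroxymethylene enaminone: 14 with =CH–OH on the benzylic carbon | CN(C)C=C(C(=O)CCCC(C)(C)O[Si](CC)(CC)CC)C(=O)C(=CO)c1ccc2OC(C)(C)C=Cc2c1O[Si](C)(C)C(C)(C)C
F5 | step 12 | 8-trimethylsilyl-6,8a-dihydro cycloadduct, C6–H and C8a–H cis (racemic, relative configuration drawn) | CC(C)(O[Si](CC)(CC)CC)CC[C@H]1C(O[Si](C(C)C)(C(C)C)C(C)C)=C([Si](C)(C)C)[C@H]2OC=C(c3ccc4OC(C)(C)C=Cc4c3O[Si](C)(C)C(C)(C)C)C(=O)C2=C1O[Si](C)(C)C(C)(C)C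
F6 | step 12 | 8-trimethylsilyl analogue of 24 | CC(C)(O[Si](CC)(CC)CC)CCc1c(O[Si](C(C)C)(C(C)C)C(C)C)c([Si](C)(C)C)c2occ(-c3ccc4c(c3O[Si](C)(C)C(C)(C)C)C=CC(C)(C)O4)c(=O)c2c1O[Si](C)(C)C(C)(C)C
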